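The earlier runs and the new flask are calculated with made-up constants; the scatter is artificial.

In a one-step world I would scale a single constant by substrate times catalyst. The equations on the card make a cycle instead, so I count laps.

| flask | substrate | coupling partner | free catalyst | temperature | remark | time |
|---|---|---|---|---|---|---|
| Thursday's | 10 mM (fed, over 5.0 min) | 15 mM | 0.060 mM | 10 °C | run made earlier |  |
| Friday's | 10 mM (fed, over 5.0 min) | 15 mM | 0.29 mM | 32 °C | run made earlier |  |
| ash | 10 mM | 15.0 mM | 0.050 mM | 40 °C | everything together at the start | 20 min |
| birch | 10 mM (fed, over 5.0 min) | 15.0 mM | 0.20 mM | 0 °C |  | 20 min |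

| run | time / min | product / % | substrate / % |
|---|---|---|---|
| Thursday's | 2.00 | 0.5 | 38.5 |
| Thursday's | 4.00 | 2.2 | 77.5 |
| Thursday's | 6.00 | 4.2 | 94.9 |
| Thursday's | 8.00 | 6.1 | 92.5 |
| Thursday's | 10.0 | 8.3 | 91.4 |
| Thursday's | 12.0 | 11.0 | 88.8 |
| Friday's | 0.333 | 0.9 | 6.4 |
| Friday's | 0.500 | 0.7 | 8.7 |
| Friday's | 0.833 | 2.2 | 13.7 |
| Friday's | 1.50 | 8.6 | 21.1 |
| Friday's | 2.50 | 18.9 | 30.9 |
| Friday's | 4.00 | 38.7 | 40.3 |

(readings scatter by 0.5 percentage points)

* which one finishes higher in amount of product, in percent of the substrate charged ("neither" within 2 percentage points) (ash / birch / neither)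
* amount of product at the end, in percent of the substrate charged, ash
* amount of product at the end, in percent of the substrate charged, birch

- what may be going on: catalyst intermediate C -> free catalyst + product; catalyst intermediate B <-> by-product + catalyst intermediate C; substrate + free catalyst -> catalyst intermediate A; coupling partner + catalyst intermediate A <-> catalyst intermediate B
- percentages count the whole charge, also what has not yet gone in

My measure is the lap time: catalyst as a fraction of the substrate charge, divided by the fraction of that charge turned per minute (the inverse of the turnover frequency). Late in Thursday's run it reads 0.529 min. In Friday's run I count substrate gone, meaning fed less standing. The lap reads 0.326 min with 17.4 % of the charge standing, and 0.211 min with 35.6 %. So I split Friday's lap into a wait of 0.0390 min divided by the substrate fraction, plus a cycle part of 0.102 min.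

Temperature comes first. Friday's whole lap, taken with a fixed factor per degree, gives 0.804 min at 0 °C. Going round again with the cycle part gives 1.12 min, my lap time at birch's temperature. The same line puts the cycle part at 0.0558 min for ash.

Catalyst comes next: birch holds 4.00 times ash's charge, and by hand product follows catalyst over lap, times time. The feed comes last. I count birch's laps from the end of its feed, which gives 26.8 %. Ash starts with all its substrate, and its wait grows as substrate falls. Whole substrate throughout gives 105 %, which the charge forbids. Half the substrate put back gives 74.8 %, and that answer's mean substrate gives 84.7 %. I commit to 79.8 % for ash.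

The forecast also says ash, but with ash at 65 % and birch at 38 %, holding that “substrate capture partly limits”.

The flask gives ash: ash 79.9 %, birch 22.5 %.

    catalyst intermediate C → free catalyst + product (k = 1.80 min⁻¹, Ea = 75.0 kJ mol⁻¹)
    catalyst intermediate B ⇌ by-product + catalyst intermediate C (K = 0.00570 M, k = 3.60 min⁻¹, Ea = 79.0 kJ mol⁻¹, ΔH = 20.0 kJ mol⁻¹)
    substrate + free catalyst → catalyst intermediate A (k = 380 L mol⁻¹ min⁻¹, Ea = 36.0 kJ mol⁻¹)
    coupling partner + catalyst intermediate A ⇌ catalyst intermediate B (K = 500 L mol⁻¹, k = 250 L mol⁻¹ min⁻¹, Ea = 40.0 kJ mol⁻¹, ΔH = −9.00 kJ mol⁻¹)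
    (constants at 0 °C)

Temperature is the main reason ash stands higher than birch. Birch's own lap over its second half reads 1.69 min, longer than my 1.12 min. Ash's charge run at birch's temperature is the proof: it gives 6.69 %. Birch read at 50 min is the further case: my lap reckons 80.3 %, and that flask gives 51.0 %.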